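**Retrosynthetic overview**
1. Target 11 is (2S)-8-hydroxy-5,6,7,3',4'-pentamethoxyflavanone; the last step only unmasks the C4 ketone from S,S-ketal 10.
2. Key disconnection: C2–C3 and C4–C4a are cut together, a formal [4+2] (oxa-Povarov) annulation of an O-aryl oxocarbenium ion (C4a=C8a–O1=C2, a cationic 2-oxadiene) with ketene dithioacetal 7 (C3=C4 at the ketone oxidation level).
3. The oxocarbenium ion is stored as 2-aryl-1,3-benzodioxole 6, a temporary ring that ties C2 to both O1 and O8; its opening in the key step builds ring C and frees the 8-OH at once.
4. Enabling feature: ring A carries O1 and O8 on neighbouring carbons (C8a, C8), the 7-OMe next to O8 makes O8 the chelated leaving oxygen, and C4a is the only C–H of ring A (ortho to O1 and 5-OMe, para to 7-OMe).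
5. Ring order: ring A is bought (1) and oxygenated to catechol 3; the dioxole ring is closed with the ring B aldehyde 4; ring C closes in the key step as the dioxole opens.

Key step: step 3

Remark: flavanone numbering (O1, C2, C3, C4, C4a, C5–C8, C8a; ring A benzo ring, ring B dimethoxyphenyl, ring C pyranone) is used for the precursors as well; 7 and both antipodes of Ph-pybox are assumed to be commercial.

Step 1
Reactants: 1 3,4,5-trimethoxyphenol
Product: 3 3,4,5-trimethoxybenzene-1,2-diol, via 3,4,5-trimethoxy-1,2-benzoquinone 2 (not isolated)
Conditions: IBX (1.1 equiv), DMF, rt; then aq Na2S2O4, EtOAc, rt, under argon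
Reagents that add atoms: 2-iodoxybenzoic acid (IBX), O=C1OI(=O)(O)c2ccccc12
Why: Ortho-selective phenol oxygenation by 2-iodoxybenzoic acid (aryloxy ligand on pentavalent iodine, intramolecular oxygen delivery to an ortho carbon, the two ortho positions of 1 being equivalent) followed by dithionite reduction of o-quinone 2 should give the air-sensitive catechol 3 without touching the methyl ethers.

Step 2
Reactants: 3 3,4,5-trimethoxybenzene-1,2-diol; 4 3,4-dimethoxybenzaldehyde
Product: 6 2-(3,4-dimethoxyphenyl)-4,5,6-trimethoxy-1,3-benzodioxole (racemic at the acetal carbon), via veratraldehyde dimethyl acetal 5 (not isolated)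
Conditions: 4, HC(OMe)3, PPTS (cat.), MeOH, 50 °C, evaporate; then 3, PPTS (cat.), toluene, 90 °C, MeOH distilled off, under argon
Reagents that add atoms: none
Why: Acid-catalysed acetal exchange should close the five-membered dioxole ring because both phenolic oxygens of 3 sit on neighbouring carbons and methanol is removed, the weak acid keeping Friedel–Crafts alkylation of the free ring carbon slow; the acetal stereocenter forms as a racemate, which does not matter because it is ionized in step 3.

Step 3
Reactants: 6 2-(3,4-dimethoxyphenyl)-4,5,6-trimethoxy-1,3-benzodioxole; 7 1,1-bis(methylsulfanyl)ethene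
Product: 10 (2S)-2-(3,4-dimethoxyphenyl)-5,6,7-trimethoxy-4,4-bis(methylsulfanyl)-3,4-dihydro-2H-chromen-8-ol, via oxocarbenium zwitterion 8 (not isolated), via thiocarbenium zwitterion 9 (not isolated)
Conditions: Sc(OTf)3 (10 mol %), Ph-pybox (12 mol %; enantiomer chosen for 2S), 7 (2 equiv, slow addition), 4 Å MS, CH2Cl2, −40 to −20 °C; then Et3N, aq NaHCO3
Reagents that add atoms: none
Why: Proposed new method: Sc(OTf)3 bearing the pybox ligand should bind acetal 6 at the oxygen that becomes O8 and at the neighbouring 7-methoxy oxygen, cleave that C–O bond and leave zwitterion 8, an O-aryl oxocarbenium ion (C4a=C8a–O1=C2) with a scandium aryloxide ortho to it; the CH2 terminus of ketene dithioacetal 7 adds to the oxocarbenium carbon (bond C3–C2) to give thiocarbenium zwitterion 9, whose cationic carbon is attacked by C4a in a Friedel–Crafts step (bond C4–C4a), and the proton lost on rearomatization frees the 8-hydroxyl from scandium and turns the catalyst over. The closest known reaction types are the SnCl4-promoted racemic oxa-Povarov annulation of aryl mixed acetals with alkenes, the Povarov reaction of chelating 2-hydroxyphenyl imines catalysed by chiral Sc(OTf)3 complexes, and the acid-induced cyclization of ketene dithioacetals onto electron-rich arenes. Ring C closes in a 6-exo-trig mode at the exocyclic C=S+ bond of 9 (the arene bond C4a–C8a lies inside the new ring), so the whole event is a stepwise formal [4+2] annulation. The only new stereocenter, C2, is set in the addition of 7 to 8: the pybox ligand on the scandium aryloxide held ortho to the cation is expected to shield one face, attack on the Si face of the oxocarbenium carbon gives 2S, and a first run shows which ligand enantiomer delivers that configuration. The step needs (a) ionization at O8 and not at O1, secured by the 7-methoxy group that makes O8 the only bidentate binding site, (b) C- over O-capture of 9, secured because capture by the aryloxide gives a seven-membered S,S,O-orthoester that reopens while attack by C4a is irreversible, and (c) addition of 7 faster than Friedel–Crafts attack of a second molecule of 6 on 8, secured by the far higher nucleophilicity of the ketene dithioacetal used in excess.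

Step 4
Reactants: 10 (2S)-2-(3,4-dimethoxyphenyl)-5,6,7-trimethoxy-4,4-bis(methylsulfanyl)-3,4-dihydro-2H-chromen-8-ol
Product: 11 (2S)-2-(3,4-dimethoxyphenyl)-8-hydroxy-5,6,7-trimethoxy-2,3-dihydro-4H-chromen-4-one
Conditions: HgCl2 (2.2 equiv), CaCO3, MeCN–H2O (4:1), rt
Reagents that add atoms: water, O
Why: Thiophile-assisted hydrolysis of an S,S-ketal (divalent mercury binds sulfur, the thiocarbenium ion stabilized by ring A is captured by water) should release the C4 ketone under buffered, non-basic and non-oxidizing conditions, so that C2 is not epimerized by retro-oxa-Michael opening and the electron-rich phenol ring A is not oxidized.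

**Compound list**
1 | 3,4,5-trimethoxyphenol | COc1cc(O)cc(OC)c1OC | starting material
2 | 3,4,5-trimethoxycyclohexa-3,5-diene-1,2-dione (3,4,5-trimethoxy-1,2-benzoquinone) | COC1=CC(=O)C(=O)C(OC)=C1OC | intermediate
3 | 3,4,5-trimethoxybenzene-1,2-diol | COc1cc(O)c(O)c(OC)c1OC | intermediate
4 | 3,4-dimethoxybenzaldehyde | COc1ccc(C=O)cc1OC | starting material
5 | 4-(dimethoxymethyl)-1,2-dimethoxybenzene (veratraldehyde dimethyl acetal) | COc1ccc(C(OC)OC)cc1OC | intermediate
6 | 2-(3,4-dimethoxyphenyl)-4,5,6-trimethoxy-1,3-benzodioxole (racemic) | COc1ccc(C2Oc3cc(OC)c(OC)c(OC)c3O2)cc1OC | intermediate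
7 | 1,1-bis(methylsulfanyl)ethene (ketene dimethyl dithioacetal) | C=C(SC)SC | starting material
8 | [(3,4-dimethoxyphenyl)methylidene](3,4,5-trimethoxy-2-oxidophenyl)oxonium, oxocarbenium zwitterion (scandium on the aryloxide oxygen not drawn) | COc1ccc(C=[O+]c2cc(OC)c(OC)c(OC)c2[O-])cc1OC | intermediate
9 | [(3S)-3-(3,4-dimethoxyphenyl)-1-(methylsulfanyl)-3-(3,4,5-trimethoxy-2-oxidophenoxy)propylidene](methyl)sulfonium, thiocarbenium zwitterion (scandium on the aryloxide oxygen not drawn) | COc1ccc([C@H](CC(SC)=[S+]C)Oc2cc(OC)c(OC)c(OC)c2[O-])cc1OC | intermediate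
10 | (2S)-2-(3,4-dimethoxyphenyl)-5,6,7-trimethoxy-4,4-bis(methylsulfanyl)-3,4-dihydro-2H-chromen-8-ol | COc1ccc([C@@H]2CC(SC)(SC)c3c(c(O)c(OC)c(OC)c3OC)O2)cc1OC | intermediate
11 | (2S)-2-(3,4-dimethoxyphenyl)-8-hydroxy-5,6,7-trimethoxy-2,3-dihydro-4H-chromen-4-one | COc1ccc([C@@H]2CC(=O)c3c(c(O)c(OC)c(OC)c3OC)O2)cc1OC | target

**Step count**
Total steps: 4. Longest linear sequence: 4 steps (1 → 3 → 6 → 10 → 11).

**Steps most likely to fail**

Step 3 (Proposed new method). What may go wrong:
- poor facial selectivity at the oxocarbenium carbon, since the chiral scandium aryloxide is not bonded to the cationic oxygen;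
- opening of the dioxole at the wrong acetal oxygen, which gives an ion that cannot close ring C;
- loss of enantiomeric purity by reversible ionization of the benzylic C2–O1 bond of 9 or 10;
- acid-induced oligomerization of 7.

Fallback, known chemistry only, setting out from 3 and returning at 11. Friedel–Crafts C-acetylation of 3 at its only free ring carbon (AcOH, BF3·OEt2, 80 °C) should give 1-(2,3-dihydroxy-4,5,6-trimethoxyphenyl)ethanone F1. Claisen formylation with ethyl formate and NaH, then acid cyclodehydration (HCl, AcOH), should give 8-hydroxy-5,6,7-trimethoxy-4H-chromen-4-one F2, since only the hydroxyl ortho to the acyl group can close the pyranone. Enantioselective conjugate addition of (3,4-dimethoxyphenyl)boronic acid to F2 under divalent-palladium catalysis (Pd(OCOCF3)2, the t-BuPyOx antipode that gives 2S, NH4PF6, H2O, ClCH2CH2Cl, 60 °C) should then give 11 directly.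

Step 2. What may go wrong: Friedel–Crafts alkylation of the electron-rich free ring carbon of 3 or 6 by the oxocarbenium ion under acid catalysis, and air oxidation of the catechol during the long heating.

Fallback, setting out from 3 and 4 and returning at 6, avoiding acid altogether. Aldehyde 4 is converted to 4-(dichloromethyl)-1,2-dimethoxybenzene F3 ((COCl)2, Ph3PO (cat.), CHCl3, rt). Double O-alkylation of 3 with F3 (Cs2CO3, degassed DMF, rt to 50 °C) should close the dioxole ring to 6 under basic conditions, where only the oxygens of 3 are nucleophilic.

Step 1. What may go wrong: over-oxidation of the very electron-rich ring, or oxidative demethylation to a p-quinone in place of ortho-oxygenation.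

Fallback, setting out from 1 and returning at 3. Magnesium-mediated ortho-formylation of 1 (MgCl2, Et3N, paraformaldehyde, MeCN, reflux) should give 6-hydroxy-2,3,4-trimethoxybenzaldehyde F4. Dakin oxidation of F4 (H2O2, aq NaOH, 0 °C to rt, then acidification under argon) replaces the formyl group by hydroxyl and should give 3.

Further compounds
F1 | step 3 | 1-(2,3-dihydroxy-4,5,6-trimethoxyphenyl)ethanone | CC(=O)c1c(O)c(O)c(OC)c(OC)c1OC
F2 | step 3 | 8-hydroxy-5,6,7-trimethoxy-4H-chromen-4-one | O=c1ccoc2c(O)c(OC)c(OC)c(OC)c12
F3 | step 2 | 4-(dichloromethyl)-1,2-dimethoxybenzene | COc1ccc(C(Cl)Cl)cc1OC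
F4 | step 1 | 6-hydroxy-2,3,4-trimethoxybenzaldehyde | COc1cc(O)c(C=O)c(OC)c1OC
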